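**Strategy.** Ring B of the eudesmane core is disconnected at C7–C8. The key step joins three components around a cyclohexenone that becomes ring A: a methyl Grignard reagent adds to C10 under copper–NHC control, the enolate picks up methyl propiolate at C5, and acid unmasks an aldehyde (C8) on the C9 arm. C7, now the remote carbon of a vinylogous β-keto ester (C4=O, C5, C6=C7, ester C11), condenses with C8 and closes ring B as a C5=C6/C7=C8 dienone. Because C5 is left trigonal, one hydrogenation opposite the C10 methyl group sets C5 and C7; methylenation at C4, acid-mediated addition of magnolol and methyl Grignard addition complete the target.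

Key step: step 2

Remark: eudesmane numbering is used (ring A = C1–C5, C10; ring B = C5–C10; C11 is the side-chain carbon on C7; C14 and C15 are the methyl groups on C10 and C4); in step 2 the enantiomer of the NHC ligand is taken that gives (R) at C10.

Step 1
Reactants: 1 3-ethoxycyclohex-2-en-1-one; 2 (1,3-dioxolan-2-ylmethyl)magnesium bromide
Product: 4 3-(1,3-dioxolan-2-ylmethyl)cyclohex-2-en-1-one, via magnesium alkoxide 3 (not isolated)
Conditions: THF, 0 → 40 °C; then aq HCl (1 M), 0 °C, short contact
Reagents that add atoms: water, O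
Why: Stork–Danheiser sequence: the Grignard reagent adds 1,2 to the vinylogous ester, and brief cold aqueous acid hydrolyses the enol ether and eliminates the tertiary hydroxyl with loss of ethanol, which transposes the carbonyl while the more robust dioxolane should survive; no stereocentre is formed.

Step 2
Reactants: 4 3-(1,3-dioxolan-2-ylmethyl)cyclohex-2-en-1-one; 5 methyl propiolate
Product: 9 methyl (4aR)-4a-methyl-8-oxo-4,4a,5,6,7,8-hexahydronaphthalene-2-carboxylate, via magnesium enolate 6 (not isolated), via acetal keto enoate 7 (not isolated), via keto aldehyde 8 (not isolated)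
Conditions: MeMgBr, Cu(OTf)2 (cat.), chiral hydroxyalkyl imidazolinium salt (NHC precursor, cat.), Et2O, 0 °C; then 5, −78 → −20 °C; then aq HCl (3 M), THF, 23 → 50 °C
Reagents that add atoms: methylmagnesium bromide, C[Mg]Br
Why: Copper–NHC-catalysed asymmetric conjugate addition of the methyl Grignard reagent to 4 forms the C10 quaternary centre under ligand control and gives the regiodefined magnesium enolate 6, which adds in Michael fashion through C5 to methyl propiolate; the vinyl anion is quenched by the now doubly activated C5–H, so the adduct rests as the dienolate of the vinylogous β-keto ester 7. Aqueous acid then cleaves the dioxolane to aldehyde 8, and the dienol attacks C8 through its remote carbon C7 (intramolecular vinylogous Knoevenagel/aldol condensation), loss of water giving the conjugated dienone 9. The closest known reactions are tandem conjugate addition–enolate trapping and the Knoevenagel condensation of vinylogous β-dicarbonyl compounds with aldehydes. Ring B closes at C7–C8 in the 6-(enolexo)-exo-trig mode. C10 (R) is the only stereocentre formed and is set by the chiral ligand, while C5 and C7 become trigonal, so no ring-fusion stereochemistry has to be controlled here. The step needs C–C bonding at C7 and not at C5 or C3: attack from C5 would give a four-membered ring, the aldol from C3 gives a bicyclo[2.2.2]octanol that cannot dehydrate and should revert, and only the C7 pathway is drained by irreversible dehydration to the fully conjugated system.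

Step 3
Reactants: 9 methyl (4aR)-4a-methyl-8-oxo-4,4a,5,6,7,8-hexahydronaphthalene-2-carboxylate
Product: 10 methyl (2R,4aR,8aR)-4a-methyl-8-oxodecahydronaphthalene-2-carboxylate
Conditions: H2 (1 atm), 10% Pd/C, EtOAc, 23 °C
Reagents that add atoms: none
Why: Heterogeneous catalytic hydrogenation should add hydrogen syn to both trisubstituted alkenes from the α-face, opposite the axial C10 methyl group (as in the hydrogenation of Δ5-steroids), which sets C5 (H α, trans ring fusion) and C7 (H α, ester β and equatorial).

Step 4
Reactants: 10 methyl (2R,4aR,8aR)-4a-methyl-8-oxodecahydronaphthalene-2-carboxylate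
Product: 11 methyl (2R,4aR,8aS)-4a-methyl-8-methylidenedecahydronaphthalene-2-carboxylate
Conditions: Zn, CH2Br2, TiCl4, THF–CH2Cl2, 0 → 23 °C
Reagents that add atoms: dibromomethane, BrCBr
Why: Lombardo methylenation converts the hindered C4 ketone into the exocyclic alkene under non-basic conditions, so the epimerisable C5 centre and the ester should be untouched (the 8aS label reflects only a change in CIP priority).

Step 5
Reactants: 11 methyl (2R,4aR,8aS)-4a-methyl-8-methylidenedecahydronaphthalene-2-carboxylate; 12 magnolol
Product: 13 methyl (2R,4aR,8R,8aR)-8-{[2'-hydroxy-5,5'-di(prop-2-en-1-yl)-[1,1'-biphenyl]-2-yl]oxy}-4a,8-dimethyldecahydronaphthalene-2-carboxylate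
Conditions: 12 (excess), TfOH (cat.), CH2Cl2, −40 → −20 °C
Reagents that add atoms: none
Why: Brønsted acid-catalysed Markovnikov hydroaryloxylation: protonation of the 1,1-disubstituted alkene gives the tertiary C4 cation, which one phenol oxygen of magnolol should capture from the equatorial α-face because the axial β-face is blocked by the syn-axial C10 methyl group, setting C4 (R); the monosubstituted allyl groups are protonated far more slowly and the low temperature favours kinetic O-alkylation.

Step 6
Reactants: 13 methyl (2R,4aR,8R,8aR)-8-{[2'-hydroxy-5,5'-di(prop-2-en-1-yl)-[1,1'-biphenyl]-2-yl]oxy}-4a,8-dimethyldecahydronaphthalene-2-carboxylate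
Product: 14 eudesmagnolol
Conditions: MeMgBr (excess), THF, 0 → 23 °C; aq NH4Cl
Reagents that add atoms: methylmagnesium bromide, C[Mg]Br
Why: Double Grignard addition to the methyl ester (after deprotonation of the phenol) should form the C11 tertiary alcohol; the aryl ether, the allyl groups and all stereocentres are not affected.

**Compound list**

1 | 3-ethoxycyclohex-2-en-1-one | CCOC1=CC(=O)CCC1 | starting material
2 | (1,3-dioxolan-2-ylmethyl)magnesium bromide | Br[Mg]CC1OCCO1 | starting material
3 | bromomagnesium 1-(1,3-dioxolan-2-ylmethyl)-3-ethoxycyclohex-2-en-1-olate (racemic) | CCOC1=CC(O[Mg]Br)(CC2OCCO2)CCC1 | intermediate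
4 | 3-(1,3-dioxolan-2-ylmethyl)cyclohex-2-en-1-one | O=C1C=C(CC2OCCO2)CCC1 | intermediate
5 | methyl propiolate (methyl prop-2-ynoate) | C#CC(=O)OC | starting material
6 | bromomagnesium (3R)-3-(1,3-dioxolan-2-ylmethyl)-3-methylcyclohex-1-en-1-olate | Br[Mg]OC1=C[C@@](C)(CC2OCCO2)CCC1 | intermediate
7 | methyl (2E)-3-[(2R)-2-(1,3-dioxolan-2-ylmethyl)-2-methyl-6-oxocyclohexyl]prop-2-enoate (ring C1 epimeric or enolised) | O=C1CCC[C@](C)(CC2OCCO2)C1/C=C/C(=O)OC | intermediate
8 | methyl (2E)-3-[(2R)-2-methyl-6-oxo-2-(2-oxoethyl)cyclohexyl]prop-2-enoate (ring C1 epimeric or enolised) | O=C1CCC[C@](C)(CC=O)C1/C=C/C(=O)OC | intermediate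
9 | methyl (4aR)-4a-methyl-8-oxo-4,4a,5,6,7,8-hexahydronaphthalene-2-carboxylate | O=C1CCC[C@]2(C)CC=C(C(=O)OC)C=C12 | intermediate
10 | methyl (2R,4aR,8aR)-4a-methyl-8-oxodecahydronaphthalene-2-carboxylate (trans-fused, ester equatorial) | O=C1CCC[C@]2(C)CC[C@@H](C(=O)OC)C[C@H]21 | intermediate
11 | methyl (2R,4aR,8aS)-4a-methyl-8-methylidenedecahydronaphthalene-2-carboxylate | C=C1CCC[C@]2(C)CC[C@@H](C(=O)OC)C[C@H]21 | intermediate
12 | magnolol (5,5'-diallylbiphenyl-2,2'-diol) | C=CCc1ccc(O)c(-c2cc(CC=C)ccc2O)c1 | starting material
13 | methyl (2R,4aR,8R,8aR)-8-{[2'-hydroxy-5,5'-di(prop-2-en-1-yl)-[1,1'-biphenyl]-2-yl]oxy}-4a,8-dimethyldecahydronaphthalene-2-carboxylate | C=CCc1ccc(O)c(-c2cc(CC=C)ccc2O[C@]2(C)CCC[C@]3(C)CC[C@@H](C(=O)OC)C[C@H]32)c1 | intermediate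
14 | eudesmagnolol, 2-[(2R,4aR,8R,8aR)-8-{[2'-hydroxy-5,5'-di(prop-2-en-1-yl)-[1,1'-biphenyl]-2-yl]oxy}-4a,8-dimethyldecahydronaphthalen-2-yl]propan-2-ol | C=CCc1ccc(O)c(-c2cc(CC=C)ccc2O[C@]2(C)CCC[C@]3(C)CC[C@@H](C(C)(C)O)C[C@H]32)c1 | target

**Step count and risks**

Total steps: 6. Longest linear sequence: 6 steps (1 → 14).

Steps most likely to fail:

1. Step 5. The tertiary ether forms reversibly, so the C4 cation may instead eliminate to ring alkenes, epimerise C5 through the tetrasubstituted C4=C5 alkene, alkylate the arene at carbon, or the acid may attack the allyl groups. Fallback: setting out from 11, a cobalt-catalysed MHAT/radical–polar crossover hydroalkoxylation (Co(salen) [Co(C16H14N2O2)] cat., N-fluoro-2,4,6-trimethylpyridinium triflate, PhSiH3, PhCF3, 0 °C) with 5,5'-dibromo-2,2'-biphenol generates the C4 cation equivalent irreversibly and without Brønsted acid. It should give methyl (2R,4aR,8R,8aR)-8-[(5,5'-dibromo-2'-hydroxybiphenyl-2-yl)oxy]-4a,8-dimethyldecahydronaphthalene-2-carboxylate F1. Double Stille allylation (allyltributylstannane, Pd(PPh3)4, DMF, 90 °C) then comes back to the route at 13.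

2. Step 2. The magnesium enolate may deprotonate the propiolate instead of adding to it, the dienolate may lactonise to a 2-pyranone, the enantioselectivity of the conjugate addition may erode, or the acid stage may stop before cyclodehydration. Fallback: setting out from 4, the same conjugate addition is quenched with Me3SiCl to give {[(3R)-3-(1,3-dioxolan-2-ylmethyl)-3-methylcyclohex-1-en-1-yl]oxy}trimethylsilane F2. A Mukaiyama addition to methyl 3,3-dimethoxypropanoate (Me3SiOTf cat., CH2Cl2, −78 °C) gives methyl 3-[(2R)-2-(1,3-dioxolan-2-ylmethyl)-2-methyl-6-oxocyclohexyl]-3-methoxypropanoate F3. Aqueous HCl followed by piperidinium acetate in toluene (loss of methanol and ethane-1,2-diol, then condensation) comes back to the route at 9.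

3. Step 3. Facial selectivity may be poor, or C5 may lose its configuration when hydrogen adds 1,4 to the enone and the resulting enol ketonises unselectively; the trans ketone is not strongly favoured thermodynamically, so base cannot correct this. Fallback: setting out from 9, Luche reduction (NaBH4, CeCl3·7H2O, MeOH, −40 °C) removes the enone and gives methyl (4aR)-8-hydroxy-4a-methyl-4,4a,5,6,7,8-hexahydronaphthalene-2-carboxylate F4. Hydrogenation (H2, 10% Pd/C) of this diene, whose β-face is shielded by both the C10 methyl and the C4 hydroxyl group and which has no ketone enol pathway, gives methyl (2R,4aR,8aR)-8-hydroxy-4a-methyldecahydronaphthalene-2-carboxylate F5. Dess–Martin oxidation comes back to the route at 10.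

Further compounds
F1 | step 5 | methyl (2R,4aR,8R,8aR)-8-[(5,5'-dibromo-2'-hydroxybiphenyl-2-yl)oxy]-4a,8-dimethyldecahydronaphthalene-2-carboxylate | Brc1ccc(O)c(-c2cc(Br)ccc2O[C@]2(C)CCC[C@]3(C)CC[C@@H](C(=O)OC)C[C@H]32)c1
F2 | step 2 | {[(3R)-3-(1,3-dioxolan-2-ylmethyl)-3-methylcyclohex-1-en-1-yl]oxy}trimethylsilane | C[Si](C)(C)OC1=C[C@@](C)(CC2OCCO2)CCC1
F3 | step 2 | methyl 3-[(2R)-2-(1,3-dioxolan-2-ylmethyl)-2-methyl-6-oxocyclohexyl]-3-methoxypropanoate (diastereomer mixture) | O=C1CCC[C@](C)(CC2OCCO2)C1C(OC)CC(=O)OC
F4 | step 3 | methyl (4aR)-8-hydroxy-4a-methyl-4,4a,5,6,7,8-hexahydronaphthalene-2-carboxylate (C8 epimers) | OC1CCC[C@]2(C)CC=C(C(=O)OC)C=C12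
F5 | step 3 | methyl (2R,4aR,8aR)-8-hydroxy-4a-methyldecahydronaphthalene-2-carboxylate (C8 epimers) | OC1CCC[C@]2(C)CC[C@@H](C(=O)OC)C[C@H]21
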